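The earlier runs and the new flask stem from a simulated flask from invented constants.

At early times each run climbs steeply, and the first readings put both orders near one: 1.05 in reagent from delta over alpha, and 1.10 in starting material from epsilon over alpha. These are readings, with their scatter.

| flask | starting material | reagent | time |
|---|---|---|---|
| alpha | 0.500 M | 1.00 M |  |
| epsilon | 0.750 M | 1.00 M |  |
| delta | 0.500 M | 1.50 M |  |
| zeta | 0.500 M | 3.00 M | 29 min |

| run | time / min | [target] / M |
|---|---|---|
| alpha run | 4.1 | 0.064 |
| alpha run | 8.3 | 0.110 |
| alpha run | 12 | 0.150 |
| alpha run | 17 | 0.176 |
| alpha run | 21 | 0.192 |
| alpha run | 25 | 0.194 |
| alpha run | 29 | 0.201 |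
| epsilon run | 4.1 | 0.100 |
| epsilon run | 8.3 | 0.169 |
| epsilon run | 12 | 0.208 |
| epsilon run | 17 | 0.246 |
| epsilon run | 21 | 0.275 |
| epsilon run | 25 | 0.273 |
| epsilon run | 29 | 0.289 |
| delta run | 4.1 | 0.098 |
| delta run | 8.3 | 0.161 |
| delta run | 12 | 0.196 |
| delta run | 17 | 0.225 |
| delta run | 21 | 0.235 |
| delta run | 25 | 0.244 |
| delta run | 29 | 0.245 |

(scatter of a reading: 0.004 M)

- Overall: starting material + reagent -> target.
- Constant volume, constant temperature.
- "The second partner" is reagent.
- An order is taken over about fifteen percent of the charge, up and down.

- the exponent of [starting material] in the starting rate at the charge of the alpha run (at the point where two percent of the starting material have become target) (one fixed amount of target, the same in the runs compared)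
- the exponent of [reagent] in the starting rate at the charge of the alpha run (at the point where two percent of the starting material have become target)
- target in the zeta run at 29 min, as a share of the starting material charged
- which of these the readings show (the product decays / nothing beyond the main steps / two substrates go astray together / the substrate pairs with itself / the second partner is lost by itself / the product speeds the reaction)

My bench rule is to hold c(reagent) at its charge and treat the loss of starting material as pseudo-first-order. In the delta run, the overall equation lets the starting material use at most 33.3% of the reagent. The first delta reading gives a pace of 0.0532 min⁻¹. Held to the end, that pace gives 78.6% of the charge at 29 min. I call this the ceiling, and it is an estimate, not a bound.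

The delta run reads 49.0% there, less than the ceiling, so this is where the rule stops. I carry the ratio of the two as the delivery: 62.3%. The delivery is the target read late as a share of the ceiling from the early pace. The alpha run, reckoned the same way, delivers 64.8%.

For the zeta run I scale the pace with reagent to 0.106 min⁻¹. The ceiling becomes 95.4%, and with the delivery of the delta run held fixed, my own estimate is 59.5%.

The forecast gives orders of 1.02 and 1.02, 68%, and "nothing beyond the main steps", on the ground that “a reversible main step explains everything”. Its share for the zeta run stands above mine.

The zeta run gives 56.5% at 29 min, with orders of 1.0 and 1.0, and the answer is that the product decays. The loss of target to decomposed product moves the readings by 12 units of the scatter, as a root mean square.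

    starting material + reagent → target (0.03840 L mol⁻¹ min⁻¹)
    starting material + reagent → side product (0.008700 L mol⁻¹ min⁻¹)
    target → decomposed product (0.01554 min⁻¹)

The zeta run delivers 59.2% of its ceiling, against my 62.3% from the delta run. The first reading of the epsilon run gives a ceiling of 63.7%, so the zeta delivery puts target in the epsilon run at 0.283 M, and the epsilon reading at 29 min is 0.289 M.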